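## The problem

Target 12 is a 1-aryl-1,2-dihydronaphthalene: ring B (C1, C2, C3, C4, C4a, C8a) is fused to a catechol ring A (hydroxyls on C6 and C7), C1 bears a 4-hydroxyphenyl group, C2 and C3 each bear a 2,4-dihydroxybenzoyl group, and C3=C4 is conjugated with the C3 ketone and with ring A. Its thirty carbons are those of two chalcones joined α-carbon to α-carbon (C2–C3) and from the β-carbon of one (C1) to an ortho carbon of the catechol ring of the other (C8a). The central C2–C3 bond is therefore the middle of a 1,4-diketone and links two carbons of like polarity, which plain enolate chemistry cannot unite. There are two adjacent stereocentres, C1 (R) and C2 (S), with the aryl and aroyl groups trans. C2 is α to a ketone and can enolise, whereas the diarylmethine C1 cannot; once C1 is fixed the trans arrangement is the thermodynamic one and holds C2, but if C2 is made first it must pass its configuration to C1 before any enolisation. Seven phenols (one an air-sensitive catechol), a 2'-hydroxy enone that can close to a chromanone under base, and a dihydronaphthalene that aromatises under oxidants mean the phenols must stay masked to the last step and every oxidation must come before it. The enabling feature is that C2–C3 is exactly the bond a head-to-head [2+2] photocycloaddition of the two enone double bonds creates, its companion bond C1–C4 joining two carbons that each carry an electron-rich aryl group. Because C8a lies para to the C6 oxygen and the C1 aryl group stabilises a cation, one-electron oxidation can later break C1–C4 and reconnect C1 to C8a, and the 2'-hydroxyl beside the C2 carbonyl is the chelating handle through which a chiral Lewis acid can control C2.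

## Retrosynthesis

**12 ⇒ 11.** The seven phenolic O–H bonds are traced back to O–CH3 bonds of the heptamethyl ether 11, the (1R,2S)-dihydronaphthalene with methoxy groups at every oxygenated position. Methyl is preferred over benzyl or acetal protection because it is inert to aqueous base, to a Lewis acid, to triplet sensitisation and to a one-electron oxidant under acid, and because all four methylated building blocks are commercial. The skeleton is unchanged, but 11 has no free catechol and can be purified normally. The forward reaction must cleave seven aryl methyl ethers without touching the enone, the C2 stereocentre or the dihydronaphthalene.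

**11 ⇒ 10.** C1–C8a is cut, C1 is rejoined to C4 and C3 regains its hydrogen, which turns ring B into the four-membered ring C1–C2–C3–C4 of the all-trans cyclobutane 10 (aroyl groups on C2 and C3, aryl groups on C1 and C4). Against the Diels–Alder-type cuts at C1–C2 and C3–C4, this one keeps the C2–C3 bond and the C2 configuration in the precursor and reduces what remains to a single cycloaddition. Compound 10 has no alkene, and its C1, C3 and C4 configurations need not be correct because they are erased or reset. The forward reaction is an oxidation that breaks only C1–C4, closes C1 onto C8a trans to the C2 aroyl group, and then removes a second electron and the C3 proton, all without enolising C2.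

**10 ⇒ 9.** One O–CH3 bond is cut at the 2'-oxygen of the aroyl group on C2, giving phenol 9. The free phenol is needed for the cycloaddition but is a liability in the oxidation, where it could capture the C1 cation through oxygen. Capping it with the same methyl group used elsewhere costs one step and no extra deprotection. The forward reaction only has to alkylate a hydrogen-bonded phenol without C-alkylation of the two cyclobutyl ketones.

**9 ⇒ 4 + 8.** C2–C3 and C1–C4 are cut together, a retro-[2+2] that returns two enones: 2'-hydroxychalcone 4 (C1, C2, the 4-methoxyphenyl group and the hydroxyaroyl group) and tetramethoxychalcone 8 (C3, C4, the veratryl group and the dimethoxybenzoyl group). Against a stepwise oxidative coupling of two saturated ketone enolates, this cut needs no later dehydrogenation. The two halves differ exactly where a catalyst can tell them apart, since only 4 has a chelating 2'-hydroxyl. Both precursors are flat, achiral compounds; two C–C bonds, one ring and four stereocentres appear in this step. The forward reaction must be cross-selective, head-to-head and face-selective at C2.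

**4 ⇒ 1 + 2 and 8 ⇒ 5 + 6.** Each enone C=C bond is cut by a retro-aldol condensation through the β-hydroxy ketones 3 and 7. This leads to acetophenone 1 and aldehyde 2 for the first chalcone, and acetophenone 5 and aldehyde 6 for the second, all commercial. No other cut reaches purchasable materials in one step. The forward condensations only need to give the (E)-enones.

## Roads not taken

**Alternative 1:** The cut removes three bonds of ring A (C4a–C8a, C5–C6, C7–C8). The acyclic enediyne A2, which already carries both aroyl groups, the 4-methoxyphenyl group and both stereocentres, would be cocyclised with bis(pinacolatoboryl)ethyne A3 by CpCo(CO)2 or Cp*RuCl(cod) to the diboronate A1, closing ring A and ring B at once. Oxidation of the two C–B bonds and demethylation would lead to 12.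
- Merits: cocyclisation of a tethered diyne with an alkyne is a well-established reaction type; the catechol oxygens enter regiospecifically; nothing depends on the electronic bias of ring A.
- Weak points: the key step creates neither stereocentre, so C1 and C2 must be set by separate asymmetric chemistry while A2 is built. In A2 the C2–H is α to a ketone and next to an enyne, and the C1–H is propargylic and benzylic, so isomerisation to allenes and loss of configuration are likely under basic or metal-mediated conditions. The enone and aryl ketones compete for the low-valent metal. A2 itself needs several steps, and two further operations follow the key step.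
- Comparison: alternative 1 is ahead in precedent for its key step and avoids an oxidative ring expansion altogether. The chosen plan sets against this that its key step builds the central C2–C3 bond and the C2 stereocentre catalytically from two one-step chalcones, in six steps overall.

**Alternative 2:** The cut is at the two aryl–carbonyl bonds. The bis(3-methoxyphenyl) diester A5 of the dihydronaphthalene diacid would be treated with TiCl4, or irradiated, so that both acyl groups move from oxygen to the ring carbon ortho to it, giving the bis(2-hydroxy-4-methoxyphenyl) diketone A4; demethylation would then give 12.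
- Merits: the 1-aryl-1,2-dihydronaphthalene-2,3-dicarboxylate skeleton is classical cyclolignan chemistry; the 2'-hydroxyl groups emerge free; no cyclobutane or radical cation is involved.
- Weak points: each acyl group must choose one of three ring positions (the wanted carbon para to the methoxy group, the carbon between the two oxygens, and the carbon para to the ester oxygen), and it must do so twice, so mixtures are expected. Hot TiCl4 generates an acylium ion next to the C2–H and invites ketene formation and intermolecular acyl transfer. The photochemical variant runs through radical pairs and the dihydronaphthalene chromophore absorbs as well. The stereocentres again have to be made beforehand.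
- Comparison: alternative 2 rests on a better-known ring B synthesis than the chosen plan's ring expansion. Its key step, however, adds no skeletal bond of the carbocycle and no stereocentre, and its double regioselectivity is doubtful. The chosen plan sets against it skeletal construction and stereocontrol in one catalytic step.

**Alternative 3:** The cut is at C1–C2 and C3–C4. Under 365 nm light with Ti(OiPr)4 and a TADDOL ligand, the photoenol of the o-benzylbenzaldehyde A7 would add across the diaroylethylene A8 to give the 4-hydroxytetralin A6 (1,2-trans, 2,3-trans, 3,4-cis). Dehydration would give A4 and demethylation 12.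
- Merits: the reaction type is known, with asymmetric variants for simpler 2-alkylbenzaldehydes. The step is convergent, closes ring B and sets all relative configurations at once. The symmetric dienophile removes any regiochemical question, and the later dehydration installs C3=C4 directly.
- Weak points: a diarylmethane photoenol must form with its aryl group outward, and asymmetric induction on this class is not established. A8 has two chelating 2'-hydroxyls that compete for titanium, and it absorbs and isomerises at the irradiation wavelength. A7 and A8 each need their own short synthesis.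
- Comparison: alternative 3 is closer to precedent than the chosen plan, which contains two steps without direct precedent, and is of similar length. The chosen plan sets against it commercial-plus-one-step precursors, a catalyst–substrate chelate of defined geometry for the absolute configuration, and the direct α,α-bond construction that mirrors the likely biogenesis.

Key step: step 3

Assumption: the (S,S) antipode of the pybox ligand is taken to shield the face of chelated 4 that leads to the (2S) series (the (R,R) ligand is used if the sense proves opposite), and short-lived species (triplets, biradicals, radical cations, carbocations) are described in words and not numbered.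

## Route

Step 1
Reactants: 1 1-(2-hydroxy-4-methoxyphenyl)ethanone; 2 4-methoxybenzaldehyde
Product: 4 (E)-1-(2-hydroxy-4-methoxyphenyl)-3-(4-methoxyphenyl)prop-2-en-1-one, via β-hydroxy ketone 3 (not isolated)
Conditions: KOH (50% aq.), EtOH, rt; then dilute HCl
Reagents that add atoms: none
Why: Claisen–Schmidt condensation: the enolate of 1 adds to the non-enolisable aldehyde 2 to give aldol 3, which loses water by an E1cB path to the conjugated (E)-enone; at room temperature closure of the phenoxide onto the enone should stay minor.

Step 2
Reactants: 5 1-(2,4-dimethoxyphenyl)ethanone; 6 3,4-dimethoxybenzaldehyde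
Product: 8 (E)-1-(2,4-dimethoxyphenyl)-3-(3,4-dimethoxyphenyl)prop-2-en-1-one, via β-hydroxy ketone 7 (not isolated)
Conditions: KOH (aq.), EtOH, rt
Reagents that add atoms: none
Why: Claisen–Schmidt condensation as in step 1; aldol 7 dehydrates in the flask to the (E)-enone, and no free phenol is present.

Step 3
Reactants: 4 (E)-1-(2-hydroxy-4-methoxyphenyl)-3-(4-methoxyphenyl)prop-2-en-1-one; 8 (E)-1-(2,4-dimethoxyphenyl)-3-(3,4-dimethoxyphenyl)prop-2-en-1-one
Product: 9 (2-hydroxy-4-methoxyphenyl)[(1S,2S,3R,4R)-2-(2,4-dimethoxybenzoyl)-3-(3,4-dimethoxyphenyl)-4-(4-methoxyphenyl)cyclobutyl]methanone (all-trans)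
Conditions: Sc(OTf)3 (10 mol%), (S,S)-tBu-pybox (15 mol%), Ru(bpy)3(PF6)2 (2.5 mol%), 8 (3 equiv), iPrOAc/MeCN 3:1, blue LEDs, rt, degassed
Reagents that add atoms: none
Why: Proposed new method: Sc(OTf)3 and the pybox ligand bind 4 through its 2'-hydroxyl and carbonyl oxygen, which lowers its triplet energy enough for excited Ru(bpy)3(PF6)2 to transfer energy to this chelate alone, while 8, with a 2'-methoxy group and a higher triplet energy, stays in the ground state. The triplet enone bonds from its α-carbon (C2) to the α-carbon of 8 (C3), giving a triplet 1,4-biradical in which both radical centres are benzylic (C1 beside the 4-methoxyphenyl ring, C4 beside the veratryl ring). After intersystem crossing, radical–radical combination forms C1–C4 and closes the four-membered ring, so ring closure is the second stage of a stepwise [2+2]. The closest known reaction type is the enantioselective [2+2] photocycloaddition of 2'-hydroxychalcones with styrenes and dienes under the same three-component catalysis, together with the head-to-head photodimerisation of chalcones; a second enone as the ground-state partner has not been shown. C2, the only centre that is kept, is set by the pybox ligand, which shields one face of the chelated α-carbon. C3 is set in the same bond formation with the two aroyl groups turned away from each other, and C1 and C4 are set at ring closure after rotation in the biradical, each aryl group trans to its neighbours; these three centres are later erased or reset. The step needs cross-coupling over homodimerisation, which selective excitation of chelated 4 and the excess of 8 should secure, and head-to-head regiochemistry, which follows from the doubly benzylic biradical.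

Step 4
Reactants: 9 (2-hydroxy-4-methoxyphenyl)[(1S,2S,3R,4R)-2-(2,4-dimethoxybenzoyl)-3-(3,4-dimethoxyphenyl)-4-(4-methoxyphenyl)cyclobutyl]methanone
Product: 10 [(1S,2S,3R,4R)-3-(3,4-dimethoxyphenyl)-4-(4-methoxyphenyl)cyclobutane-1,2-diyl]bis[(2,4-dimethoxyphenyl)methanone]
Conditions: MeI, K2CO3, DMF, rt
Reagents that add atoms: iodomethane, SMILES CI
Why: Williamson O-methylation of the hydrogen-bonded phenol; carbonate is too weak to C-alkylate the ketones, and the all-trans cyclobutane is the thermodynamic isomer, so reversible enolisation cannot change C2. The ether closes the oxygen trap that could otherwise capture the C1 cation in step 5.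

Step 5
Reactants: 10 [(1S,2S,3R,4R)-3-(3,4-dimethoxyphenyl)-4-(4-methoxyphenyl)cyclobutane-1,2-diyl]bis[(2,4-dimethoxyphenyl)methanone]
Product: 11 [(1R,2S)-6,7-dimethoxy-1-(4-methoxyphenyl)-1,2-dihydronaphthalene-2,3-diyl]bis[(2,4-dimethoxyphenyl)methanone]
Conditions: DDQ (1.1 equiv), TFA, CH2Cl2, 0 °C
Reagents that add atoms: none
Why: Proposed new method: DDQ with TFA should take one electron from the veratryl ring, the most electron-rich arene of 10, and the strained C1–C4 bond then breaks to a 4-methoxybenzyl cation at C1 and a veratryl-stabilised radical at C4; the only nucleophilic arene carbon within reach, the veratryl carbon para to a methoxy group, attacks C1 in a six-membered Friedel–Crafts closure on the face away from the C2 aroyl group (1,2-trans, C2 untouched), and a second oxidation at C4 with loss of the acidic C3 proton gives the C3=C4 enone. The closest known reaction types are the radical-cation cleavage of 1,2-diarylcyclobutanes and the dehydrogenative radical-cation [4+2] annulation of aryl alkenes to 1-aryl-1,2-dihydronaphthalenes, which runs through the same 1,4-radical cation.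

Step 6
Reactants: 11 [(1R,2S)-6,7-dimethoxy-1-(4-methoxyphenyl)-1,2-dihydronaphthalene-2,3-diyl]bis[(2,4-dimethoxyphenyl)methanone]
Product: 12 [(1R,2S)-6,7-dihydroxy-1-(4-hydroxyphenyl)-1,2-dihydronaphthalene-2,3-diyl]bis[(2,4-dihydroxyphenyl)methanone]
Conditions: BBr3 (15 equiv), CH2Cl2, −78 °C to rt; then MeOH, H2O, under argon
Reagents that add atoms: none
Why: Lewis acid-mediated cleavage of aryl methyl ethers (BBr3 demethylation): boron binds each ether oxygen and bromide attacks the methyl group, the two carbonyl-chelated 2'-methoxy groups going first. No bond to C1 or C2 is broken and trans-1,2 is the thermodynamic arrangement, so the configuration should survive; exclusion of air protects the catechol.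

## Compound list

1 | 1-(2-hydroxy-4-methoxyphenyl)ethanone | CC(=O)c1ccc(OC)cc1O | starting material
2 | 4-methoxybenzaldehyde | COc1ccc(C=O)cc1 | starting material
3 | 3-hydroxy-1-(2-hydroxy-4-methoxyphenyl)-3-(4-methoxyphenyl)propan-1-one (racemic aldol adduct, not isolated) | COc1ccc(C(O)CC(=O)c2ccc(OC)cc2O)cc1 | intermediate
4 | (E)-1-(2-hydroxy-4-methoxyphenyl)-3-(4-methoxyphenyl)prop-2-en-1-one | COc1ccc(/C=C/C(=O)c2ccc(OC)cc2O)cc1 | intermediate
5 | 1-(2,4-dimethoxyphenyl)ethanone | CC(=O)c1ccc(OC)cc1OC | starting material
6 | 3,4-dimethoxybenzaldehyde | COc1ccc(C=O)cc1OC | starting material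
7 | 1-(2,4-dimethoxyphenyl)-3-(3,4-dimethoxyphenyl)-3-hydroxypropan-1-one (racemic aldol adduct, not isolated) | COc1ccc(C(=O)CC(O)c2ccc(OC)c(OC)c2)c(OC)c1 | intermediate
8 | (E)-1-(2,4-dimethoxyphenyl)-3-(3,4-dimethoxyphenyl)prop-2-en-1-one | COc1ccc(C(=O)/C=C/c2ccc(OC)c(OC)c2)c(OC)c1 | intermediate
9 | (2-hydroxy-4-methoxyphenyl)[(1S,2S,3R,4R)-2-(2,4-dimethoxybenzoyl)-3-(3,4-dimethoxyphenyl)-4-(4-methoxyphenyl)cyclobutyl]methanone, all-trans | O=C([C@H]1[C@H](c2ccc(OC)c(OC)c2)[C@@H](c2ccc(OC)cc2)[C@@H]1C(=O)c1ccc(OC)cc1O)c1ccc(OC)cc1OC | intermediate
10 | [(1S,2S,3R,4R)-3-(3,4-dimethoxyphenyl)-4-(4-methoxyphenyl)cyclobutane-1,2-diyl]bis[(2,4-dimethoxyphenyl)methanone], all-trans | O=C([C@H]1[C@H](c2ccc(OC)c(OC)c2)[C@@H](c2ccc(OC)cc2)[C@@H]1C(=O)c1ccc(OC)cc1OC)c1ccc(OC)cc1OC | intermediate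
11 | [(1R,2S)-6,7-dimethoxy-1-(4-methoxyphenyl)-1,2-dihydronaphthalene-2,3-diyl]bis[(2,4-dimethoxyphenyl)methanone] | O=C(C1=Cc2cc(OC)c(OC)cc2[C@@H](c2ccc(OC)cc2)[C@@H]1C(=O)c1ccc(OC)cc1OC)c1ccc(OC)cc1OC | intermediate
12 | [(1R,2S)-6,7-dihydroxy-1-(4-hydroxyphenyl)-1,2-dihydronaphthalene-2,3-diyl]bis[(2,4-dihydroxyphenyl)methanone] | O=C(C1=Cc2cc(O)c(O)cc2[C@@H](c2ccc(O)cc2)[C@@H]1C(=O)c1ccc(O)cc1O)c1ccc(O)cc1O | target

## Step count and risks

Total step count: 6. Longest linear sequence: 5 (steps 1, 3, 4, 5 and 6; step 2 is the convergent branch).

**Step 3 (key step, proposed new method).** The most likely failure is homodimerisation and E/Z isomerisation of excited 4 outrunning addition to 8, because an enone is a poorer ground-state partner for a triplet than a styrene. Also possible are first bond formation at the β-carbon, which would give head-to-tail adducts, and weak facial discrimination at C2 when the incoming alkene is itself a bulky enone.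

Fallback by known chemistry, setting out from 2, 5 and 8 and returning at 10:
- Claisen–Schmidt condensation of 5 with 2 (KOH, EtOH) gives (E)-1-(2,4-dimethoxyphenyl)-3-(4-methoxyphenyl)prop-2-en-1-one F1, which has no hydroxyl and so no excited-state proton transfer.
- F1 and an excess of 8 are irradiated in MeCN at 405 nm with thioxanthone as triplet sensitiser. This is a mixed head-to-head photodimerisation of chalcones in which both partners are excited. After chromatographic removal of homocoupled material it should give the all-trans cross-adduct as the racemate, that is 10 together with its mirror image [(1R,2R,3S,4S)-3-(3,4-dimethoxyphenyl)-4-(4-methoxyphenyl)cyclobutane-1,2-diyl]bis[(2,4-dimethoxyphenyl)methanone] F2.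
- Resolution on a chiral stationary phase delivers 10, which re-enters at step 5; step 4 is then not needed.

**Step 5 (proposed new method).** The radical cation may undergo full cycloreversion to the two chalcones (loss of C2–C3) in place of ring closure. The C1 cation may lose the C2 proton, which erases the only stereocentre carried from step 3. DDQ may go on to aromatise the product to the naphthalene.

Fallback by known chemistry, setting out from F1 (made from 2 and 5 as above) and returning at 11:
- Commercial (2-formyl-4,5-dimethoxyphenyl)boronic acid is condensed with ethylene glycol (TsOH, toluene, removal of water) to the doubly protected 2-[2-(1,3-dioxolan-2-yl)-4,5-dimethoxyphenyl]-1,3,2-dioxaborolane F3.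
- Asymmetric 1,4-addition of F3 to F1 (Hayashi–Miyaura reaction: [RhCl(C2H4)2]2, the BINAP antipode that delivers the (R)-diarylmethine, aqueous KOH, dioxane) sets C1 and gives (3R)-1-(2,4-dimethoxyphenyl)-3-[2-(1,3-dioxolan-2-yl)-4,5-dimethoxyphenyl]-3-(4-methoxyphenyl)propan-1-one F4.
- Its lithium enolate (LiN(SiMe3)2, THF, −78 °C) is alkylated at C2 with commercial 2-bromo-1-(2,4-dimethoxyphenyl)ethanone, forming C2–C3 and giving 1,4-bis(2,4-dimethoxyphenyl)-2-[(R)-[2-(1,3-dioxolan-2-yl)-4,5-dimethoxyphenyl](4-methoxyphenyl)methyl]butane-1,4-dione F5 (both C2 epimers are usable).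
- Aqueous HCl in THF removes the acetal to 2-[(1R)-2-(2,4-dimethoxybenzoyl)-4-(2,4-dimethoxyphenyl)-1-(4-methoxyphenyl)-4-oxobutyl]-4,5-dimethoxybenzaldehyde F6, which is not isolated. Warming with piperidinium acetate closes ring B by intramolecular aldol condensation between C3 and the aldehyde carbon C4, and the enolisable C2 settles trans to the C1 aryl group, giving 11.

**Step 6.** Cleavage of the methoxy groups para to the carbonyls may be incomplete at the point where Lewis acid-promoted side reactions begin. These are bromide addition to the enone, double-bond migration and aromatisation of the dihydronaphthalene. The free catechol may also oxidise during work-up.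

Fallback by a switch of protecting group to benzyl, setting out from 4 and 8 and returning at 12:
- BBr3 in CH2Cl2 demethylates the simple chalcones, a standard route to polyhydroxychalcones. Compound 4 gives isoliquiritigenin, (E)-1-(2,4-dihydroxyphenyl)-3-(4-hydroxyphenyl)prop-2-en-1-one F7, and 8 gives butein, (E)-1-(2,4-dihydroxyphenyl)-3-(3,4-dihydroxyphenyl)prop-2-en-1-one F8.
- Benzyl bromide and K2CO3 in acetone alkylate the two non-chelated hydroxyls of F7 and leave the hydrogen-bonded 2'-hydroxyl, giving (E)-1-[4-(benzyloxy)-2-hydroxyphenyl]-3-[4-(benzyloxy)phenyl]prop-2-en-1-one F9. Excess benzyl bromide with K2CO3 in warm DMF alkylates all four hydroxyls of F8 to (E)-1-[2,4-bis(benzyloxy)phenyl]-3-[3,4-bis(benzyloxy)phenyl]prop-2-en-1-one F10.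
- F9 and F10 are taken through the conditions of step 3, step 4 (benzyl bromide in place of MeI) and step 5. This gives in turn the all-trans cyclobutane phenol [4-(benzyloxy)-2-hydroxyphenyl][(1S,2S,3R,4R)-2-[2,4-bis(benzyloxy)benzoyl]-3-[3,4-bis(benzyloxy)phenyl]-4-[4-(benzyloxy)phenyl]cyclobutyl]methanone F11, its benzyl ether [(1S,2S,3R,4R)-3-[3,4-bis(benzyloxy)phenyl]-4-[4-(benzyloxy)phenyl]cyclobutane-1,2-diyl]bis{[2,4-bis(benzyloxy)phenyl]methanone} F12, and the dihydronaphthalene [(1R,2S)-6,7-bis(benzyloxy)-1-[4-(benzyloxy)phenyl]-1,2-dihydronaphthalene-2,3-diyl]bis{[2,4-bis(benzyloxy)phenyl]methanone} F13.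
- BCl3 with pentamethylbenzene as cation scavenger in CH2Cl2 at −78 °C removes the seven benzyl groups under much milder conditions than the methyl ether cleavage, and without hydrogenating C3=C4, to give 12.

Further compounds
F1 | step 3 | (E)-1-(2,4-dimethoxyphenyl)-3-(4-methoxyphenyl)prop-2-en-1-one | COc1ccc(/C=C/C(=O)c2ccc(OC)cc2OC)cc1
F2 | step 3 | [(1R,2R,3S,4S)-3-(3,4-dimethoxyphenyl)-4-(4-methoxyphenyl)cyclobutane-1,2-diyl]bis[(2,4-dimethoxyphenyl)methanone] (mirror image of 10) | O=C([C@@H]1[C@@H](c2ccc(OC)c(OC)c2)[C@H](c2ccc(OC)cc2)[C@H]1C(=O)c1ccc(OC)cc1OC)c1ccc(OC)cc1OC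
F3 | step 5 | 2-[2-(1,3-dioxolan-2-yl)-4,5-dimethoxyphenyl]-1,3,2-dioxaborolane | COc1cc(B2OCCO2)c(cc1OC)C1OCCO1
F4 | step 5 | (3R)-1-(2,4-dimethoxyphenyl)-3-[2-(1,3-dioxolan-2-yl)-4,5-dimethoxyphenyl]-3-(4-methoxyphenyl)propan-1-one | COc1cc(C2OCCO2)c(cc1OC)[C@@H](c1ccc(OC)cc1)CC(=O)c1ccc(OC)cc1OC
F5 | step 5 | 1,4-bis(2,4-dimethoxyphenyl)-2-[(R)-[2-(1,3-dioxolan-2-yl)-4,5-dimethoxyphenyl](4-methoxyphenyl)methyl]butane-1,4-dione (C2 epimers) | COc1cc(C2OCCO2)c(cc1OC)[C@@H](c1ccc(OC)cc1)C(CC(=O)c1ccc(OC)cc1OC)C(=O)c1ccc(OC)cc1OC
F6 | step 5 | 2-[(1R)-2-(2,4-dimethoxybenzoyl)-4-(2,4-dimethoxyphenyl)-1-(4-methoxyphenyl)-4-oxobutyl]-4,5-dimethoxybenzaldehyde (C2 epimers, not isolated) | COc1cc(C=O)c(cc1OC)[C@@H](c1ccc(OC)cc1)C(CC(=O)c1ccc(OC)cc1OC)C(=O)c1ccc(OC)cc1OC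
F7 | step 6 | (E)-1-(2,4-dihydroxyphenyl)-3-(4-hydroxyphenyl)prop-2-en-1-one | O=C(/C=C/c1ccc(O)cc1)c1ccc(O)cc1O
F8 | step 6 | (E)-1-(2,4-dihydroxyphenyl)-3-(3,4-dihydroxyphenyl)prop-2-en-1-one | O=C(/C=C/c1ccc(O)c(O)c1)c1ccc(O)cc1O
F9 | step 6 | (E)-1-[4-(benzyloxy)-2-hydroxyphenyl]-3-[4-(benzyloxy)phenyl]prop-2-en-1-one | O=C(/C=C/c1ccc(OCc2ccccc2)cc1)c1ccc(OCc2ccccc2)cc1O
F10 | step 6 | (E)-1-[2,4-bis(benzyloxy)phenyl]-3-[3,4-bis(benzyloxy)phenyl]prop-2-en-1-one | O=C(/C=C/c1ccc(OCc2ccccc2)c(OCc2ccccc2)c1)c1ccc(OCc2ccccc2)cc1OCc1ccccc1
F11 | step 6 | [4-(benzyloxy)-2-hydroxyphenyl][(1S,2S,3R,4R)-2-[2,4-bis(benzyloxy)benzoyl]-3-[3,4-bis(benzyloxy)phenyl]-4-[4-(benzyloxy)phenyl]cyclobutyl]methanone | O=C([C@H]1[C@H](c2ccc(OCc3ccccc3)c(OCc3ccccc3)c2)[C@@H](c2ccc(OCc3ccccc3)cc2)[C@@H]1C(=O)c1ccc(OCc2ccccc2)cc1O)c1ccc(OCc2ccccc2)cc1OCc1ccccc1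
F12 | step 6 | [(1S,2S,3R,4R)-3-[3,4-bis(benzyloxy)phenyl]-4-[4-(benzyloxy)phenyl]cyclobutane-1,2-diyl]bis{[2,4-bis(benzyloxy)phenyl]methanone} | O=C([C@H]1[C@H](c2ccc(OCc3ccccc3)c(OCc3ccccc3)c2)[C@@H](c2ccc(OCc3ccccc3)cc2)[C@@H]1C(=O)c1ccc(OCc2ccccc2)cc1OCc1ccccc1)c1ccc(OCc2ccccc2)cc1OCc1ccccc1
F13 | step 6 | [(1R,2S)-6,7-bis(benzyloxy)-1-[4-(benzyloxy)phenyl]-1,2-dihydronaphthalene-2,3-diyl]bis{[2,4-bis(benzyloxy)phenyl]methanone} | O=C(C1=Cc2cc(OCc3ccccc3)c(OCc3ccccc3)cc2[C@@H](c2ccc(OCc3ccccc3)cc2)[C@@H]1C(=O)c1ccc(OCc2ccccc2)cc1OCc1ccccc1)c1ccc(OCc2ccccc2)cc1OCc1ccccc1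
A1 | alternative 1 | [(1R,2S)-1-(4-methoxyphenyl)-6,7-bis(4,4,5,5-tetramethyl-1,3,2-dioxaborolan-2-yl)-1,2-dihydronaphthalene-2,3-diyl]bis[(2,4-dimethoxyphenyl)methanone] | O=C(C1=Cc2cc(B3OC(C)(C)C(C)(C)O3)c(B3OC(C)(C)C(C)(C)O3)cc2[C@@H](c2ccc(OC)cc2)[C@@H]1C(=O)c1ccc(OC)cc1OC)c1ccc(OC)cc1OC
A2 | alternative 1 | (3E,5S,6S)-4,5-bis(2,4-dimethoxybenzoyl)-6-(4-methoxyphenyl)oct-3-ene-1,7-diyne | C#C[C@@H](c1ccc(OC)cc1)[C@H](C(=O)c1ccc(OC)cc1OC)/C(C(=O)c1ccc(OC)cc1OC)=C\C#C
A3 | alternative 1 | 2,2'-(ethyne-1,2-diyl)bis(4,4,5,5-tetramethyl-1,3,2-dioxaborolane) | CC1(C)OB(OC1(C)C)C#CB1OC(C)(C)C(C)(C)O1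
A4 | alternative 2 | [(1R,2S)-6,7-dimethoxy-1-(4-methoxyphenyl)-1,2-dihydronaphthalene-2,3-diyl]bis[(2-hydroxy-4-methoxyphenyl)methanone] | O=C(C1=Cc2cc(OC)c(OC)cc2[C@@H](c2ccc(OC)cc2)[C@@H]1C(=O)c1ccc(OC)cc1O)c1ccc(OC)cc1O
A5 | alternative 2 | bis(3-methoxyphenyl) (1R,2S)-6,7-dimethoxy-1-(4-methoxyphenyl)-1,2-dihydronaphthalene-2,3-dicarboxylate | O=C(Oc1cccc(OC)c1)C1=Cc2cc(OC)c(OC)cc2[C@@H](c2ccc(OC)cc2)[C@@H]1C(=O)Oc1cccc(OC)c1
A6 | alternative 3 | 1,2-trans-2,3-trans-3,4-cis [4-hydroxy-6,7-dimethoxy-1-(4-methoxyphenyl)-1,2,3,4-tetrahydronaphthalene-2,3-diyl]bis[(2-hydroxy-4-methoxyphenyl)methanone] | O=C([C@H]1[C@@H](O)c2cc(OC)c(OC)cc2[C@@H](c2ccc(OC)cc2)[C@@H]1C(=O)c1ccc(OC)cc1O)c1ccc(OC)cc1O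
A7 | alternative 3 | 4,5-dimethoxy-2-(4-methoxybenzyl)benzaldehyde | COc1ccc(Cc2cc(OC)c(OC)cc2C=O)cc1
A8 | alternative 3 | (E)-1,4-bis(2-hydroxy-4-methoxyphenyl)but-2-ene-1,4-dione | COc1ccc(C(=O)/C=C/C(=O)c2ccc(OC)cc2O)c(O)c1
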